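The ring is opened at the bond between its methyl-bearing alkene carbon C3 and the acetoxy carbinol C4, the alkenyl–carbinol bond of the ring allylic acetate (C2=C3–C4–O). An intramolecular Nozaki–Hiyama–Kishi reaction closes the six-membered ring, turns a (Z)-iodoalkene into the endocyclic C2=C3 bond and sets C4 in one operation. Its precursor is an acyclic iodo aldehyde that already carries the angelate, the side-chain acetate and the other four stereocentres. It comes from (R)-citronellic acid, whose ten carbons become C1 and C6–C11 with their methyl groups. A rose-oxide-type cis δ-lactone relays its stereocentre to C9 and C6, and a prenyl group is the latent C5–C4 acetaldehyde unit.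

Key step: step 10

Remark on numbering: the ring is C1 (O-angelate), C2H=C3(CH3), C4 (OAc), C5H2 and C6. The side chain is C7H(CH3), C8H2, C9H(OAc) and C10H=C11(CH3)2. The target is 1S,4R,6S,7R,9R, with O1 and O4 cis to each other and both trans to the side chain.
Assumption: compounds 1, 6, 9 and 16 are taken as commercial.

Step 1
Reactants: 1 (R)-citronellic acid
Product: 4 (3R,5E)-7-hydroxy-3,7-dimethyloct-5-enoic acid, via hydroxy selenide 2 (not isolated), via selenoxide 3 (not isolated)
Conditions: PhSeCl, MeCN–H2O (5:1), rt; then 30% H2O2, 0 °C to rt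
Reagents that add atoms: water (O)
Why: Markovnikov anti-hydroxyselenenylation places OH on the tertiary carbon C11 and PhSe on C10, and the selenoxide syn-elimination can only take a C9 hydrogen, so a single E tertiary allylic alcohol should form while C7 is untouched.

Step 2
Reactants: 4 (3R,5E)-7-hydroxy-3,7-dimethyloct-5-enoic acid
Product: 5 (4R,6R)-4-methyl-6-(2-methylprop-1-enyl)oxan-2-one (cis lactone)
Conditions: p-TsOH·H2O (5 mol %), 4 Å MS, CH2Cl2, rt
Reagents that add atoms: none
Why: Acid ionises the tertiary allylic alcohol to the dimethylallyl cation, which the carboxyl oxygen captures at its secondary end C9 (SN1′ dehydrative lactonisation, the reaction type of the rose oxide cyclisation) through a chair with methyl and isobutenyl equatorial, and since the allylic C–O bond can re-ionise the mixture should converge on the more stable cis lactone, which sets C9 as R.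

Step 3
Reactants: 5 cis lactone; 6 prenyl bromide (1-bromo-3-methylbut-2-ene)
Product: 8 (3S,4R,6R)-4-methyl-3-(3-methylbut-2-enyl)-6-(2-methylprop-1-enyl)oxan-2-one, via lithium enolate 7 (not isolated)
Conditions: LDA, THF, −78 °C; then 6, DMPU, −78 to −40 °C
Reagents that add atoms: none
Why: Kinetic lactone enolate alkylation with a reactive allylic bromide occurs on the face opposite the adjacent C7 methyl group and the cis isobutenyl group, giving the all-equatorial 3,4-trans product that sets C6 as S, and the low temperature keeps the allylic lactone enolate from an Ireland–Claisen-type ring contraction.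

Step 4
Reactants: 8 prenylated lactone; 9 1-propynyllithium
Product: 11 (5S,6R,8R)-8-hydroxy-6,10-dimethyl-5-(3-methylbut-2-enyl)undec-9-en-2-yn-4-one, via lithium lactolate 10 (not isolated)
Conditions: 9 (1.1 equiv), THF, −78 °C; AcOH quench at −78 °C
Reagents that add atoms: none
Why: Acetylide addition to a δ-lactone stops at the lithium lactolate at −78 °C, which opens to the hydroxy ynone only on the cold acidic quench, so neither double addition nor epimerisation at C6 is expected.

Step 5
Reactants: 11 hydroxy ynone
Product: 12 (4S,5S,6R,8R)-6,10-dimethyl-5-(3-methylbut-2-enyl)undec-9-en-2-yne-4,8-diol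
Conditions: Ru[(S,S)-TsDPEN](p-cymene) (5 mol %), i-PrOH, rt
Reagents that add atoms: none
Why: In the Noyori asymmetric transfer hydrogenation of an ynone the (S,S) catalyst should give the (S)-propargylic alcohol at C1 under reagent control, reinforced by the Felkin–Anh bias of C6, under base-free conditions that spare C6 and leave the (R)-allylic alcohol at C9, which is mismatched for dehydrogenation, untouched.

Step 6
Reactants: 12 propargylic/allylic diol
Product: 14 (2Z,4S,5S,6R,8R)-2-iodo-6,10-dimethyl-5-(3-methylbut-2-enyl)undeca-2,9-diene-4,8-diol, via oxaaluminacycle 13 (not isolated)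
Conditions: Red-Al, THF, 0 °C to rt; then I2, THF, −78 °C
Reagents that add atoms: iodine (II)
Why: Hydroxyl-directed trans-hydroalumination of the propargylic alcohol places aluminium on the distal carbon C3 in a five-membered oxaaluminacycle, and iodinolysis with retention at low temperature should give only the (Z)-iodoalkene with iodine cis to C1 while the remote trisubstituted alkenes are left alone.

Step 7
Reactants: 14 iodo diol
Product: 15 (2Z,4S,5S,6R,8R)-4-hydroxy-2-iodo-6,10-dimethyl-5-(3-methylbut-2-enyl)undeca-2,9-dien-8-yl acetate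
Conditions: Ac2O (1.05 equiv), pyridine, CH2Cl2, 0 °C
Reagents that add atoms: acetic anhydride (CC(=O)OC(C)=O)
Why: In this site-selective acylation the C9 hydroxyl has a CH2 neighbour whereas the C1 hydroxyl is flanked by the fully branched C6 and the Z-iodoalkene, so one equivalent of anhydride without a nucleophilic catalyst should acetylate C9–OH only.

Step 8
Reactants: 15 hydroxy acetate; 16 angelic acid ((Z)-2-methylbut-2-enoic acid)
Product: 18 (2Z,4S,5S,6R,8R)-8-acetoxy-2-iodo-6,10-dimethyl-5-(3-methylbut-2-enyl)undeca-2,9-dien-4-yl (Z)-2-methylbut-2-enoate, via mixed anhydride 17 (not isolated)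
Conditions: 16, 2,4,6-Cl3C6H2COCl, Et3N, toluene, rt; then 15, 80 °C
Reagents that add atoms: none
Why: Yamaguchi-type mixed anhydride esterification without DMAP is the established way to acylate hindered secondary alcohols with angelic acid without Z to E drift to the tiglate, and C1 keeps its configuration because its C–O bond is not touched.

Step 9
Reactants: 18 prenyl iodoalkene diester
Product: 20 (2Z,4S,5S,6R,8R)-8-acetoxy-2-iodo-6,10-dimethyl-5-(2-oxoethyl)undeca-2,9-dien-4-yl (Z)-2-methylbut-2-enoate, via ozonide 19 (not isolated)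
Conditions: O3 (1 equiv, Sudan Red 7B end point), CH2Cl2, −78 °C; then Me2S, −78 °C to rt
Reagents that add atoms: ozone ([O-][O+]=O)
Why: Electrophilic ozone should attack the only electron-rich alkene, the isolated prenyl double bond, faster than the alkenes deactivated by an allylic acetate, by iodine plus an allylic ester or by ester conjugation (the selectivity pattern of geranyl acetate), and reductive work-up of the ozonide unmasks the C5–C4 CH2CHO unit.

Step 10
Reactants: 20 iodoalkene aldehyde
Product: 22 (1S,4R,6S)-6-[(2R,4R)-4-acetoxy-6-methylhept-5-en-2-yl]-4-hydroxy-3-methylcyclohex-2-en-1-yl (Z)-2-methylbut-2-enoate, via alkenylchromium 21 (not isolated)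
Conditions: CrCl2 (8 equiv), NiCl2 (cat.), degassed DMSO, rt, 5 mM; aqueous work-up
Reagents that add atoms: none
Why: Ni(0), made in situ from NiCl2 and CrCl2, inserts into the C3–I bond with retention, transmetalation to Cr(III) gives the (Z)-alkenylchromium 21, and this adds to the tethered C4 aldehyde before aqueous work-up frees the alcohol. The closest known reaction type is the intramolecular Nozaki–Hiyama–Kishi reaction of an iodoalkene aldehyde, which is routinely run late on polyfunctional substrates. The only ring closed is the six-membered carbocycle, by 6-exo-trig attack of C3 on the C4=O group, which is geometrically possible because iodine stands cis to C1, so that the Z alkene becomes the endocyclic C2=C3 bond. C4 is set in a half-chair transition state in which the C6 side chain is equatorial and the C1 angelate pseudoequatorial, while the bulky chromium-bound oxygen takes the pseudoaxial position to escape A(1,2) strain with the C3 methyl group; this places O4 trans to the side chain and cis to O1, which is the 4R configuration. The step needs chemoselectivity for the aldehyde over three esters and for the C–I bond over two allylic esters, which the low basicity and aldehyde preference of organochromium(III) and the fast oxidative addition of the iodoalkene secure, and no leaving group sits β to the aldehyde.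

Step 11
Reactants: 22 cyclohexenol
Product: 23 (1S,4R,6S)-4-acetoxy-6-[(2R,4R)-4-acetoxy-6-methylhept-5-en-2-yl]-3-methylcyclohex-2-en-1-yl (Z)-2-methylbut-2-enoate (target)
Conditions: Ac2O, pyridine, CH2Cl2, rt
Reagents that add atoms: acetic anhydride (CC(=O)OC(C)=O)
Why: Standard acetylation of the single free allylic hydroxyl proceeds with retention at C4 and is run without DMAP to protect the angelate geometry.

Compound list
1 | (R)-citronellic acid, (3R)-3,7-dimethyloct-6-enoic acid | OC(=O)C[C@H](C)CCC=C(C)C | starting material
2 | (3R)-7-hydroxy-3,7-dimethyl-6-(phenylselanyl)octanoic acid (C6 epimers) | OC(=O)C[C@H](C)CCC([Se]c1ccccc1)C(C)(C)O | intermediate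
3 | selenoxide of 2 | OC(=O)C[C@H](C)CCC([Se](=O)c1ccccc1)C(C)(C)O | intermediate
4 | (3R,5E)-7-hydroxy-3,7-dimethyloct-5-enoic acid | OC(=O)C[C@H](C)C/C=C/C(C)(C)O | intermediate
5 | (4R,6R)-4-methyl-6-(2-methylprop-1-enyl)oxan-2-one, cis | O=C1C[C@H](C)C[C@H](C=C(C)C)O1 | intermediate
6 | prenyl bromide | CC(C)=CCBr | starting material
7 | lithium enolate of 5 | [Li]OC1=C[C@H](C)C[C@H](C=C(C)C)O1 | intermediate
8 | (3S,4R,6R)-4-methyl-3-(3-methylbut-2-enyl)-6-(2-methylprop-1-enyl)oxan-2-one | O=C1[C@@H](CC=C(C)C)[C@H](C)C[C@H](C=C(C)C)O1 | intermediate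
9 | 1-propynyllithium | [Li]C#CC | starting material
10 | lithium lactolate from 8 and 9 (anomeric centre undefined) | [Li]OC1(C#CC)[C@@H](CC=C(C)C)[C@H](C)C[C@H](C=C(C)C)O1 | intermediate
11 | (5S,6R,8R)-8-hydroxy-6,10-dimethyl-5-(3-methylbut-2-enyl)undec-9-en-2-yn-4-one | CC#CC(=O)[C@@H](CC=C(C)C)[C@H](C)C[C@H](C=C(C)C)O | intermediate
12 | (4S,5S,6R,8R)-6,10-dimethyl-5-(3-methylbut-2-enyl)undec-9-en-2-yne-4,8-diol | CC#C[C@@H](O)[C@@H](CC=C(C)C)[C@H](C)C[C@H](C=C(C)C)O | intermediate
13 | disodium bis-alanate of 12: O1 and C3 bound to Al(OCH2CH2OMe)2 in a five-membered oxaaluminacycle, O9 bound to AlH(OCH2CH2OMe)2 | [Na+].[Na+].CC1=C[C@H]([C@@H](CC=C(C)C)[C@H](C)C[C@H](C=C(C)C)O[AlH-](OCCOC)OCCOC)O[Al-]1(OCCOC)OCCOC | intermediate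
14 | (2Z,4S,5S,6R,8R)-2-iodo-6,10-dimethyl-5-(3-methylbut-2-enyl)undeca-2,9-diene-4,8-diol | C/C(I)=C/[C@@H](O)[C@@H](CC=C(C)C)[C@H](C)C[C@H](C=C(C)C)O | intermediate
15 | 8-monoacetate of 14 | C/C(I)=C/[C@@H](O)[C@@H](CC=C(C)C)[C@H](C)C[C@H](C=C(C)C)OC(C)=O | intermediate
16 | angelic acid | C/C=C(/C)C(=O)O | starting material
17 | angelic 2,4,6-trichlorobenzoic anhydride | C/C=C(/C)C(=O)OC(=O)c1c(Cl)cc(Cl)cc1Cl | intermediate
18 | 4-angelate 8-acetate of 14 | C/C=C(/C)C(=O)O[C@H](/C=C(/C)I)[C@@H](CC=C(C)C)[C@H](C)C[C@H](C=C(C)C)OC(C)=O | intermediate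
19 | 1,2,4-trioxolane (ozonide) of the prenyl alkene of 18 | C/C=C(/C)C(=O)O[C@H](/C=C(/C)I)[C@@H](CC1OOC(C)(C)O1)[C@H](C)C[C@H](C=C(C)C)OC(C)=O | intermediate
20 | iodoalkene aldehyde, 5-(2-oxoethyl) analogue of 18 | C/C=C(/C)C(=O)O[C@H](/C=C(/C)I)[C@@H](CC=O)[C@H](C)C[C@H](C=C(C)C)OC(C)=O | intermediate
21 | (Z)-alkenylchromium(III) dichloride from 20 | C/C=C(/C)C(=O)O[C@H](/C=C(/C)[Cr](Cl)Cl)[C@@H](CC=O)[C@H](C)C[C@H](C=C(C)C)OC(C)=O | intermediate
22 | (1S,4R,6S)-cyclohexenol, 4-deacetyl target | C/C=C(/C)C(=O)O[C@@H]1C=C(C)[C@H](O)C[C@H]1[C@H](C)C[C@H](C=C(C)C)OC(C)=O | intermediate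
23 | CNP0417294.1 | C/C=C(/C)C(=O)O[C@@H]1C=C(C)[C@H](OC(C)=O)C[C@H]1[C@H](C)C[C@H](C=C(C)C)OC(C)=O | target

Total step count: 11. Longest linear sequence: 11 steps, from 1 to 23.

Steps most likely to fail

Step 10. The facial selectivity at the aldehyde may be low or reversed, because the preference for a pseudoaxial chromium alkoxide rests only on a conformational argument. The fallback sets out from 20 and comes back at 23.
- The ring is closed in the same way, but the closure is no longer asked to set C4.
- The epimer mixture is oxidised with Dess–Martin periodinane to the 4-oxo cyclohexenone F1.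
- Luche reduction by axial hydride attack, as on carvone-type enones, should give the pseudoequatorial 4S alcohol F2.
- Mitsunobu inversion with acetic acid (PPh3, DIAD) installs the 4R acetate directly and gives 23.

Step 9. Ozone may also attack the C10=C11 alkene, which is shielded only by its allylic acetate. The fallback sets out from 18 and comes back at 20.
- One equivalent of buffered mCPBA at 0 °C, a more discriminating electrophile, should epoxidise the prenyl alkene to the prenyl epoxide F3.
- Periodic acid in wet ether then cleaves the epoxide to the aldehyde 20.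

Step 7. Site discrimination between the two secondary hydroxyls may be incomplete, so that acylation spreads to C1–OH. The fallback sets out from 11 and comes back at 15, so the two oxygens are never free at the same time.
- The only hydroxyl of 11 is acetylated (Ac2O, pyridine, DMAP) to the acetoxy ynone F4.
- Anti-hydroiodination with NaI in AcOH at rt gives the (Z)-β-iodoenone F5.
- Luche 1,2-reduction at −78 °C under Felkin–Anh control, with the C7 branch as the large group, gives 15. The price is substrate control at C1 instead of reagent control.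

Further compounds
F1 | step 10 | (1S,6S)-6-[(2R,4R)-4-acetoxy-6-methylhept-5-en-2-yl]-3-methyl-4-oxocyclohex-2-en-1-yl (Z)-2-methylbut-2-enoate | C/C=C(/C)C(=O)O[C@@H]1C=C(C)C(=O)C[C@H]1[C@H](C)C[C@H](C=C(C)C)OC(C)=O
F2 | step 10 | (1S,4S,6S)-cyclohexenol, C4 epimer of 22 | C/C=C(/C)C(=O)O[C@@H]1C=C(C)[C@@H](O)C[C@H]1[C@H](C)C[C@H](C=C(C)C)OC(C)=O
F3 | step 9 | prenyl epoxide of 18 (epoxide carbon undefined) | C/C=C(/C)C(=O)O[C@H](/C=C(/C)I)[C@@H](CC1OC1(C)C)[C@H](C)C[C@H](C=C(C)C)OC(C)=O
F4 | step 7 | (5S,6R,8R)-6,10-dimethyl-5-(3-methylbut-2-enyl)-4-oxoundec-9-en-2-yn-8-yl acetate | CC#CC(=O)[C@@H](CC=C(C)C)[C@H](C)C[C@H](C=C(C)C)OC(C)=O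
F5 | step 7 | (2Z,5S,6R,8R)-2-iodo-6,10-dimethyl-5-(3-methylbut-2-enyl)-4-oxoundeca-2,9-dien-8-yl acetate | C/C(I)=C/C(=O)[C@@H](CC=C(C)C)[C@H](C)C[C@H](C=C(C)C)OC(C)=O
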